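**Plan**

1. Numbering: ring A carries the ether CH2 on C1, the bridge CH2 on C2, Br on C3 and oxygens on C4 and C5; ring B carries the bridge on C1', Br on C2' and C3' and oxygens on C4' and C5'.
2. Retrosynthesis: the central CH2–O–CH2 ether is cut into two identical benzylic alcohols, which are traced back to the aldehyde with C5 and C5' methyl ethers. The three C–Br bonds of one half are then cut together, and last the bridge CH2–C2 bond is cut to a ring B benzylic chloride and a ring A arylboronate.
3. Enabling feature: with O4 and O4' free and O5 and O5' methylated, both rings are vanillin-type. C3 and C3' are the only open carbons ortho to a hydroxyl and C2' is para to the C5' methoxy group, while C2 of ring A is taken by the bridge and C6 is deactivated by the C1 aldehyde.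
4. Forward: chloride formation and borylation, Suzuki coupling of the two preformed rings (no ring is built), debenzylation, one-pot tribromination, demethylation, reduction, dehydrative dimerisation.
5. The target has no stereocentre; only positional selectivity has to be controlled.

Key step: step 5

Assumption: 4-(benzyloxy)-2-bromo-5-methoxybenzaldehyde is taken as a purchasable building block; it is otherwise one bromination away from O-benzylvanillin.

**Route**

Step 1
Reactants: 1 4-(benzyloxy)-3-methoxybenzyl alcohol
Product: 2 4-(benzyloxy)-3-methoxybenzyl chloride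
Conditions: SOCl2 (1.2 equiv), CH2Cl2, 0 °C to rt
Reagents that add atoms: thionyl chloride, O=S(Cl)Cl
Why: Chlorodehydroxylation of an electron-rich benzylic alcohol with thionyl chloride (chlorosulfite, then displacement by chloride) is fast at 0 °C and leaves both aryl ethers untouched.

Step 2
Reactants: 3 4-(benzyloxy)-2-bromo-5-methoxybenzaldehyde
Product: 4 4-(benzyloxy)-5-methoxy-2-(4,4,5,5-tetramethyl-1,3,2-dioxaborolan-2-yl)benzaldehyde
Conditions: B2pin2 (1.2 equiv), PdCl2(dppf) (3 mol %; dppf = 1,1'-bis(diphenylphosphino)ferrocene), KOAc (3 equiv), 1,4-dioxane, 90 °C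
Reagents that add atoms: bis(pinacolato)diboron, CC1(C)OB(OC1(C)C)B1OC(C)(C)C(C)(C)O1
Why: Miyaura borylation, in which zerovalent palladium inserts into the C–Br bond activated by the ortho-formyl group and the acetate-ligated palladium complex transmetallates with B2pin2, conditions under which aldehyde and benzyl ether are inert, as with 6-bromoveratraldehyde.

Step 3
Reactants: 4 4-(benzyloxy)-5-methoxy-2-(4,4,5,5-tetramethyl-1,3,2-dioxaborolan-2-yl)benzaldehyde; 2 4-(benzyloxy)-3-methoxybenzyl chloride
Product: 5 4-(benzyloxy)-2-[4-(benzyloxy)-3-methoxybenzyl]-5-methoxybenzaldehyde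
Conditions: Pd(PPh3)4 (5 mol %), K3PO4 (3 equiv), toluene/H2O (10:1), 80 °C
Reagents that add atoms: none
Why: Suzuki–Miyaura sp2–sp3 coupling (oxidative addition of the benzylic C–Cl bond to zerovalent palladium, transmetallation from the boronate, reductive elimination) is a standard diarylmethane synthesis and tolerates the free aldehyde, which a benzylic zinc or magnesium reagent would attack.

Step 4
Reactants: 5 4-(benzyloxy)-2-[4-(benzyloxy)-3-methoxybenzyl]-5-methoxybenzaldehyde
Product: 6 4-hydroxy-2-(4-hydroxy-3-methoxybenzyl)-5-methoxybenzaldehyde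
Conditions: BCl3 (5 equiv), C6HMe5 (6 equiv), CH2Cl2, −78 °C; then H2O
Reagents that add atoms: none
Why: Lewis-acid debenzylation, in which BCl3 held between the benzyloxy and the neighbouring methoxy oxygen ionises only the benzyl C–O bond at −78 °C while pentamethylbenzene traps the benzyl cation before it can alkylate the electron-rich rings, so methyl ethers and aldehyde should survive.

Step 5
Reactants: 6 4-hydroxy-2-(4-hydroxy-3-methoxybenzyl)-5-methoxybenzaldehyde; 7 bromine
Product: 10 3-bromo-2-(2,3-dibromo-4-hydroxy-5-methoxybenzyl)-4-hydroxy-5-methoxybenzaldehyde, via ring B monobromide 8 (not isolated), via 3,3'-dibromide 9 (not isolated)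
Conditions: Br2 (2.0 equiv), AcOH, 10 °C; then Br2 (1.05 equiv), 45 °C, dark
Reagents that add atoms: bromine, BrBr
Why: Three successive electrophilic aromatic brominations (arenium-ion substitution) run in one pot, the direct analogue of vanillin → 5-bromovanillin → 5,6-dibromovanillin. The free hydroxyls at C4' and C4 should send the first two equivalents to their only open ortho carbons, C3' of ring B (8) and then C3 of the formyl-deactivated ring A (9). The third equivalent should enter ring B at C2', para to the C5' methoxy group, which outranks C6' (only ortho to methoxy); ring B carries no carbonyl, so mild warming should suffice where the vanillin series needs iron catalysis. Ring A should stop at one bromine because its para-to-methoxy carbon C2 holds the bridge and C6 sits ortho to the aldehyde. No ring is closed and no stereocentre is formed; the selectivity needed is purely positional, and staged addition of three equivalents in the dark guards against a fourth bromination at C6', ipso attack at C1' and radical bromination of the bridge CH2.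

Step 6
Reactants: 10 3-bromo-2-(2,3-dibromo-4-hydroxy-5-methoxybenzyl)-4-hydroxy-5-methoxybenzaldehyde
Product: 11 3-bromo-2-(2,3-dibromo-4,5-dihydroxybenzyl)-4,5-dihydroxybenzaldehyde
Conditions: BBr3 (6 equiv), CH2Cl2, −78 °C to rt; then ice/H2O
Reagents that add atoms: none
Why: Lewis-acid ether cleavage, in which BBr3 complexes each methoxy oxygen and bromide removes the methyl group by SN2, with aryl bromides and the diarylmethane inert and the aldehyde returned on aqueous work-up, as in the demethylation of 5,6-dibromovanillin.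

Step 7
Reactants: 11 3-bromo-2-(2,3-dibromo-4,5-dihydroxybenzyl)-4,5-dihydroxybenzaldehyde
Product: 12 3-bromo-4-(2,3-dibromo-4,5-dihydroxybenzyl)-5-(hydroxymethyl)benzene-1,2-diol
Conditions: NaBH4 (3 equiv), THF/H2O (5:1), 0 °C, N2; then aq. NH4Cl to pH 6
Reagents that add atoms: none
Why: Borohydride 1,2-reduction of the aryl aldehyde, as in the reduction of 2,3-dibromo-4,5-dihydroxybenzaldehyde to lanosol, leaves aryl bromides untouched, and a cold, weakly acidic, alcohol-free work-up avoids premature solvolysis of the para-hydroxybenzylic alcohol.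

Step 8
Reactants: 12 3-bromo-4-(2,3-dibromo-4,5-dihydroxybenzyl)-5-(hydroxymethyl)benzene-1,2-diol (two molecules)
Product: 13 bis[3-bromo-2-(2,3-dibromo-4,5-dihydroxybenzyl)-4,5-dihydroxybenzyl] ether (CNP0255526.0)
Conditions: TsOH·H2O (5 mol %), 1,4-dioxane (0.5 M), 4 Å molecular sieves, 40 °C
Reagents that add atoms: none
Why: Acid-catalysed dehydrative etherification of a para-hydroxybenzylic alcohol, in which ionisation gives a benzylic cation stabilised by the C4 hydroxyl that is captured by the hydroxymethyl oxygen of a second molecule; this is the usual outcome for ring-blocked hydroxybenzyl alcohols, since every ring carbon except C6 and C6' is substituted and the bromines deactivate the rings toward C-alkylation, while the sieves remove the water.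

**Compound list**

1 | 4-(benzyloxy)-3-methoxybenzyl alcohol | COc1cc(CO)ccc1OCc1ccccc1 | starting material
2 | 4-(benzyloxy)-3-methoxybenzyl chloride | COc1cc(CCl)ccc1OCc1ccccc1 | intermediate
3 | 4-(benzyloxy)-2-bromo-5-methoxybenzaldehyde | COc1cc(C=O)c(Br)cc1OCc1ccccc1 | starting material
4 | 4-(benzyloxy)-5-methoxy-2-(4,4,5,5-tetramethyl-1,3,2-dioxaborolan-2-yl)benzaldehyde | COc1cc(C=O)c(B2OC(C)(C)C(C)(C)O2)cc1OCc1ccccc1 | intermediate
5 | 4-(benzyloxy)-2-[4-(benzyloxy)-3-methoxybenzyl]-5-methoxybenzaldehyde | COc1cc(C=O)c(Cc2ccc(OCc3ccccc3)c(OC)c2)cc1OCc1ccccc1 | intermediate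
6 | 4-hydroxy-2-(4-hydroxy-3-methoxybenzyl)-5-methoxybenzaldehyde | COc1cc(C=O)c(Cc2ccc(O)c(OC)c2)cc1O | intermediate
7 | bromine | BrBr | starting material
8 | 2-(3-bromo-4-hydroxy-5-methoxybenzyl)-4-hydroxy-5-methoxybenzaldehyde (ring B monobromide) | COc1cc(C=O)c(Cc2cc(Br)c(O)c(OC)c2)cc1O | intermediate
9 | 3-bromo-2-(3-bromo-4-hydroxy-5-methoxybenzyl)-4-hydroxy-5-methoxybenzaldehyde (3,3'-dibromide) | COc1cc(C=O)c(Cc2cc(Br)c(O)c(OC)c2)c(Br)c1O | intermediate
10 | 3-bromo-2-(2,3-dibromo-4-hydroxy-5-methoxybenzyl)-4-hydroxy-5-methoxybenzaldehyde | COc1cc(C=O)c(Cc2cc(OC)c(O)c(Br)c2Br)c(Br)c1O | intermediate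
11 | 3-bromo-2-(2,3-dibromo-4,5-dihydroxybenzyl)-4,5-dihydroxybenzaldehyde | O=Cc1cc(O)c(O)c(Br)c1Cc1cc(O)c(O)c(Br)c1Br | intermediate
12 | 3-bromo-4-(2,3-dibromo-4,5-dihydroxybenzyl)-5-(hydroxymethyl)benzene-1,2-diol | OCc1cc(O)c(O)c(Br)c1Cc1cc(O)c(O)c(Br)c1Br | intermediate
13 | bis[3-bromo-2-(2,3-dibromo-4,5-dihydroxybenzyl)-4,5-dihydroxybenzyl] ether | Oc1cc(Cc2c(COCc3cc(O)c(O)c(Br)c3Cc3cc(O)c(O)c(Br)c3Br)cc(O)c(O)c2Br)c(Br)c(Br)c1O | target

**Count and risks**

Total steps: 8. Longest linear sequence: 7 steps (steps 2 to 8 from 3, or steps 1 and 3 to 8 from 1).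

Step 5 is the most exposed step. The third bromination may lose positional control (entry at C6' in place of C2'), a fourth bromine may enter, or ipso attack at C1' may cleave the bridge. The fallback sets out from 6 and installs the bromines in two directed stages. Acetylation (Ac2O, pyridine) should give 4-acetoxy-2-(4-acetoxy-3-methoxybenzyl)-5-methoxybenzaldehyde F1. With both phenols masked, Br2 (1.05 equiv) with NaOAc in AcOH should brominate only para to the ring B methoxy group, the acetylvanillin → 6-bromovanillin pattern, giving 4-acetoxy-2-(4-acetoxy-2-bromo-5-methoxybenzyl)-5-methoxybenzaldehyde F2. K2CO3 in MeOH then frees the phenols to give 2-(2-bromo-4-hydroxy-5-methoxybenzyl)-4-hydroxy-5-methoxybenzaldehyde F3. Br2 (2.0 equiv) in AcOH at 10 °C should finally enter ortho to each hydroxyl, at C3' and C3, and the route is rejoined at 10.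

Step 8 comes next. The benzylic cation may alkylate a ring carbon (C6 or C6') or a phenol oxygen and lead to oligomers, and the acid may reopen the ether once formed. The fallback sets out from 11. Peracetylation (Ac2O, pyridine) should give 3-bromo-2-(4,5-diacetoxy-2,3-dibromobenzyl)-4,5-diacetoxybenzaldehyde F4. Reductive homo-etherification of the aldehyde (Et3SiH, FeCl3 5 mol %, MeNO2, rt) should give the octaacetate of the target, bis[4,5-diacetoxy-3-bromo-2-(4,5-diacetoxy-2,3-dibromobenzyl)benzyl] ether F5, with no free para-hydroxybenzylic cation involved. Hydrazinolysis of the aryl acetates (N2H4·H2O, THF, 0 °C, no alcohol solvent) then rejoins the route at 13.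

Step 3 is third. The electron-rich benzylic chloride may solvolyse in the aqueous base or homocouple to the bibenzyl, and the ortho-formyl boronate may protodeboronate. The fallback sets out from 2 and inverts the polarity of the coupling. Palladium-catalysed borylation of 2 (B2pin2, Pd(dba)2, P(4-MeOC6H4)3, KOAc, toluene, 50 °C) should give 2-[4-(benzyloxy)-3-methoxybenzyl]-4,4,5,5-tetramethyl-1,3,2-dioxaborolane F6. This benzylic boronate is then coupled with aryl bromide 3 (PdCl2(dppf), K3PO4, 1,4-dioxane/H2O, 90 °C) and the route is rejoined at 5; step 2 is then not needed.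

**Further compounds**

F1 | step 5 | 4-acetoxy-2-(4-acetoxy-3-methoxybenzyl)-5-methoxybenzaldehyde | COc1cc(C=O)c(Cc2ccc(OC(C)=O)c(OC)c2)cc1OC(C)=O
F2 | step 5 | 4-acetoxy-2-(4-acetoxy-2-bromo-5-methoxybenzyl)-5-methoxybenzaldehyde | COc1cc(C=O)c(Cc2cc(OC)c(OC(C)=O)cc2Br)cc1OC(C)=O
F3 | step 5 | 2-(2-bromo-4-hydroxy-5-methoxybenzyl)-4-hydroxy-5-methoxybenzaldehyde | COc1cc(C=O)c(Cc2cc(OC)c(O)cc2Br)cc1O
F4 | step 8 | 3-bromo-2-(4,5-diacetoxy-2,3-dibromobenzyl)-4,5-diacetoxybenzaldehyde | CC(=O)Oc1cc(C=O)c(Cc2cc(OC(C)=O)c(OC(C)=O)c(Br)c2Br)c(Br)c1OC(C)=O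
F5 | step 8 | bis[4,5-diacetoxy-3-bromo-2-(4,5-diacetoxy-2,3-dibromobenzyl)benzyl] ether | O(Cc1cc(OC(C)=O)c(OC(C)=O)c(Br)c1Cc1cc(OC(C)=O)c(OC(C)=O)c(Br)c1Br)Cc1cc(OC(C)=O)c(OC(C)=O)c(Br)c1Cc1cc(OC(C)=O)c(OC(C)=O)c(Br)c1Br
F6 | step 3 | 2-[4-(benzyloxy)-3-methoxybenzyl]-4,4,5,5-tetramethyl-1,3,2-dioxaborolane | COc1cc(CB2OC(C)(C)C(C)(C)O2)ccc1OCc1ccccc1
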